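**Retrosynthetic overview**
1. The target comes from hydroxyl-directed (VO(acac)₂/TBHP) epoxidation of the C7=C8 bond of a bicyclo[3.3.1]nonenone allylic diol. The epoxide is therefore the last ring formed.
2. That bicycle comes from SmI₂ reductive opening of an α,β-epoxy-ketone, with intramolecular aldol of the resulting Sm(III) enolate onto a tethered aldehyde. This forms the C4–C5 bond and closes the N-bearing ring A (C1–C2–C3–C4–C5–C9).
3. The epoxy-ketone aldehyde comes from Weitz–Scheffer epoxidation of an o-quinol. The o-quinol comes from oxidative dearomatization of a 2-alkylphenol, which forms carbocyclic ring B and the C1 tertiary carbinol.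
4. The phenol comes from L-o-tyrosine (the nine core carbons and the C3–N stereocentre) and (E)-dec-2-enoic acid. Ring order: ring B (dearomatization), then ring A (aldol), then the epoxide.

**Assumptions (stated once)**
- The absolute configuration is that of the given SMILES, and L-o-tyrosine (S) is commercially available.
- Atoms are numbered as in the target bicycle: C1 is the tertiary carbinol, C9 the ketone, C5 the CH bridgehead, C6 the CH–OH, C7/C8 the alkene, and C3 the N-bearing carbon.
- PIDA in aqueous MeCN hydroxylates the alkyl-bearing ortho carbon (C1) of the 2-alkylphenol.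
- The two C1 epimers formed are separable, and only the natural epimer is carried forward.

**Starting materials:** 1 = L-o-tyrosine, 2 = (E)-dec-2-enoic acid.

---

**Step 1**
Reactants: 1, L-o-tyrosine
Product: 3, L-o-tyrosinol, (2S)-2-amino-3-(2-hydroxyphenyl)propan-1-ol
Conditions: NaBH₄, I₂, THF, 0 °C → reflux; then MeOH, aq. NaOH
Reagents that add atoms: none
Why: In-situ borane reduces the carboxylic acid to the primary alcohol (McKennon–Meyers reduction). The α-stereocentre (C3, S) is untouched and is the only chiral-pool stereocentre.

**Step 2**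
Reactants: 3, L-o-tyrosinol; 2, (E)-dec-2-enoic acid
Product: 4, (2E)-N-[(2S)-1-hydroxy-3-(2-hydroxyphenyl)propan-2-yl]dec-2-enamide
Conditions: EDC·HCl, HOBt, iPr₂NEt, DMF/CH₂Cl₂, 0 °C → rt
Reagents that add atoms: none
Why: Carbodiimide/HOBt amide coupling acylates the amine selectively over the primary OH and the phenol. The (E)-enamide is installed now, so no late-stage N-acylation next to the epoxide is needed.

**Step 3**
Reactants: 4
Product: 5, (2E)-N-[(2S)-1-(tert-butyldimethylsilyloxy)-3-(2-hydroxyphenyl)propan-2-yl]dec-2-enamide
Conditions: TBSCl (1.05 equiv), imidazole, CH₂Cl₂, 0 °C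
Reagents that add atoms: tert-butyldimethylsilyl chloride, CC(C)(C)[Si](C)(C)Cl
Why: Limiting TBSCl at 0 °C silylates the more nucleophilic primary OH in preference to the phenol (assumed selective). This stops the free alcohol from trapping the phenoxenium in the next step as a spiro-THF ether.

**Step 4**
Reactants: 5
Product: 6, o-quinol (2E)-N-[(2S)-1-(TBSO)-3-[(1S)-1-hydroxy-2-oxocyclohexa-3,5-dien-1-yl]propan-2-yl]dec-2-enamide
Conditions: PIDA (1.1 equiv), MeCN/H₂O 9:1 (0.02 M), 0 °C, 15 min; use crude at once
Reagents that add atoms: water, O (its oxygen becomes the C1–OH)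
Why: Hypervalent-iodine oxidative dearomatization with water adding at the alkyl-bearing ortho carbon gives the 6-hydroxycyclohexa-2,4-dienone. The new C1 stereocentre forms by facial selectivity relative to C3, and the natural epimer is separated. Dilution and immediate use avoid Diels–Alder dimerization of the dienone.

**Step 5**
Reactants: 6
Product: 7, epoxy-enone (2E)-N-[(2S)-1-(TBSO)-3-[(1R,3S,6R)-3-hydroxy-2-oxo-7-oxabicyclo[4.1.0]hept-4-en-3-yl]propan-2-yl]dec-2-enamide
Conditions: tBuOOH (3 equiv), Triton B (0.1 equiv), THF, −20 → 0 °C
Reagents that add atoms: tert-butyl hydroperoxide, CC(C)(C)OO (source of the epoxide O)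
Why: Weitz–Scheffer nucleophilic epoxidation occurs at the α,β-alkene of the dienone (β-attack at C6). The peroxide adds anti to the C1 side chain, so the epoxide is cis to the C1–OH. This fixes the future C5/C6 oxygen configuration. The γ,δ-alkene (C7=C8) and the electron-poor dec-2-enamide are untouched.

**Step 6**
Reactants: 7
Product: 8, primary alcohol (2E)-N-[(2S)-1-hydroxy-3-[(1R,3S,6R)-3-hydroxy-2-oxo-7-oxabicyclo[4.1.0]hept-4-en-3-yl]propan-2-yl]dec-2-enamide
Conditions: HF·pyridine, pyridine/THF, 0 °C → rt
Reagents that add atoms: none
Why: Buffered fluoride removes the TBS ether under non-basic conditions that spare the epoxy-ketone and the tertiary alcohol. No stereocentre is changed.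

**Step 7**
Reactants: 8
Product: 9, α-acylamino aldehyde (2E)-N-[(2S)-1-oxo-3-[(1R,3S,6R)-3-hydroxy-2-oxo-7-oxabicyclo[4.1.0]hept-4-en-3-yl]propan-2-yl]dec-2-enamide. It exists largely as the spiro-lactol with the C1–OH and is used crude.
Conditions: Dess–Martin periodinane (1.5 equiv), NaHCO₃, CH₂Cl₂, 0 °C → rt
Reagents that add atoms: none
Why: Neutral, buffered DMP oxidation converts the primary alcohol to the aldehyde with minimal epimerization of C3. Lactol formation with the C1–OH further masks the sensitive aldehyde.

**Step 8**
Reactants: 9
Product: 10, bicyclo[3.3.1] enone-triol (2E)-N-[(1R,2R,3S,5S,8R)-2,5,8-trihydroxy-9-oxobicyclo[3.3.1]non-6-en-3-yl]dec-2-enamide (configuration as in the SMILES in the compound list)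
Conditions: SmI₂ (3 equiv), THF, −78 → −20 °C; quench with aq. Rochelle salt
Reagents that add atoms: none (two H come from the workup)
Why: SmI₂ reductively cleaves the α C5–O bond of the α,β-epoxy-ketone to give the Sm(III) enolate. The β C6–O is retained, cis to the C1–OH. The enolate is trapped intramolecularly by the aldehyde (Reformatsky-type aldol), closing ring A as the bicyclo[3.3.1]nonane. The C5 bridgehead configuration is enforced by the ring, with the C2–C3–C4 bridge on the face opposite the C1–OH and C6–OH. The C4–OH configuration is set by the Sm-chelated chair-like transition state (assumed to give the natural epimer).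

**Step 9**
Reactants: 10
Product: 11, the target
Conditions: VO(acac)₂ (5 mol%), tBuOOH (2 equiv), CH₂Cl₂, 0 °C → rt
Reagents that add atoms: tert-butyl hydroperoxide, CC(C)(C)OO (source of the epoxide O)
Why: Vanadium-catalysed hydroxyl-directed epoxidation of the C7=C8 alkene is directed by the allylic C1–OH and C6–OH. Both lie on the face opposite the C2–C3–C4 bridge, so the epoxide forms cis to both and sets C7 and C8. The electron-poor dec-2-enamide alkene is unreactive toward the electrophilic V(V) peroxide.

---

**Compound list**

| # | Name | SMILES | Role |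
|---|---|---|---|
| 1 | L-o-tyrosine, (2S)-2-amino-3-(2-hydroxyphenyl)propanoic acid | `N[C@@H](Cc1ccccc1O)C(=O)O` | starting material |
| 2 | (E)-dec-2-enoic acid | `CCCCCCC/C=C/C(=O)O` | starting material |
| 3 | L-o-tyrosinol | `N[C@H](CO)Cc1ccccc1O` | intermediate |
| 4 | N-decenoyl amino alcohol | `CCCCCCC/C=C/C(=O)N[C@H](CO)Cc1ccccc1O` | intermediate |
| 5 | primary TBS ether of 4 | `CCCCCCC/C=C/C(=O)N[C@H](CO[Si](C)(C)C(C)(C)C)Cc1ccccc1O` | intermediate |
| 6 | o-quinol (1S) | `CCCCCCC/C=C/C(=O)N[C@H](CO[Si](C)(C)C(C)(C)C)C[C@@]1(O)C(=O)C=CC=C1` | intermediate |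
| 7 | epoxy-enone TBS ether | `CCCCCCC/C=C/C(=O)N[C@H](CO[Si](C)(C)C(C)(C)C)C[C@@]1(O)C(=O)[C@@H]2O[C@@H]2C=C1` | intermediate |
| 8 | epoxy-enone primary alcohol | `CCCCCCC/C=C/C(=O)N[C@H](CO)C[C@@]1(O)C(=O)[C@@H]2O[C@@H]2C=C1` | intermediate |
| 9 | epoxy-enone aldehyde (lactol tautomer) | `CCCCCCC/C=C/C(=O)N[C@H](C=O)C[C@@]1(O)C(=O)[C@@H]2O[C@@H]2C=C1` | intermediate |
| 10 | bicyclo[3.3.1] enone-triol | `CCCCCCC/C=C/C(=O)N[C@H]1C[C@@]2(O)C(=O)[C@H]([C@H](O)C=C2)[C@H]1O` | intermediate |
| 11 | target | `CCCCCCC/C=C/C(=O)N[C@H]1C[C@@]2(O)C(=O)[C@H]([C@H](O)[C@@H]3O[C@@H]32)[C@H]1O` | target |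

**Total steps:** 9 (one convergent coupling, in step 2). **Longest linear sequence:** 9 steps (1 → 3 → 4 → 5 → 6 → 7 → 8 → 9 → 10 → 11).

**Three steps most likely to fail**
1. **Step 4 (dearomatization).** Risks are ortho versus para attack, the C1 diastereomer ratio and o-quinol dimerization.
   - Fallback: use a tethered-trap approach. Take the analogous phenol whose side chain ends in a C4 dimethyl acetal and oxidise with PIDA/MeOH. The acetal oxygen closes a five-membered ring onto C1, which fixes the regiochemistry and lets C3 direct the stereochemistry. Mild aqueous acid then releases the C1–OH and the C4 aldehyde as the spiro-lactol.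
2. **Step 8 (SmI₂ reductive aldol).** Possible problems are ketyl or pinacol side reactions of the aldehyde, enolate protonation, reduction of the vinylogous C6–O bond, or the wrong C4 epimer.
   - Fallback: go stepwise. Reduce the epoxy-ketone with SmI₂/tBuOH to the β-hydroxy ketone, protect the C6–OH as its TBS ether, form the TBS enol ether, and close ring A by a Mukaiyama aldol (TiCl₄ or BF₃). Adjust C4 by oxidation and directed reduction if needed.
3. **Step 5 (nucleophilic epoxidation of the unstable o-quinol).** Dimerization, α-ketol rearrangement or wrong regiochemistry (γ,δ- versus α,β-alkene) may occur.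
   - Fallback: reorder the oxidations. First epoxidise the C7=C8 alkene of o-quinol 6 with VO(acac)₂/TBHP, directed by the C1–OH. Then do the nucleophilic epoxidation of the remaining enone, desilylation, oxidation and the SmI₂ cascade. The vanadium epoxidation is simply moved earlier, so the step count is unchanged, and the C7/C8 epoxide is set before the base-sensitive enone chemistry.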